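Labdane numbering is used throughout. The route rests on a [3+3] annulation of ring A (C1–C5, C10) onto a finished ring B. It exploits that C1 and C5 flank the quaternary C10 and that C5 is α to the oxygenated C6. With C6 as ketone and C1 tied back as a cyclopropane CH2 bridging C5 and C10, ring B is a latent C1 radical/C5 enolate pair. In one flask iodide opens the C1–C5 bond, the C1 radical adds to methyl vinyl ketone (C1–C2) and base condenses C5 with the new ketone (C4=C5). The precursor is a bicyclo[4.1.0]heptan-2-one. A cuprate later completes the gem-dimethyl group.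

Key step: step 8

Remark: α/β mean below/above the ring plane as drawn for labdanes. The sense of induction of the chiral catalysts in steps 1 and 14 is taken from their accepted models; should it be opposite, the antipodal catalyst is used.

Step 1
Reactants: 1 tert-butyl acetoacetate; 2 (E)-crotonaldehyde
Product: 5 (R)-5-methylcyclohex-2-en-1-one, via Michael adduct 3 (not isolated), via keto ester 4 (not isolated)
Conditions: (S)-2-{bis[3,5-bis(trifluoromethyl)phenyl](trimethylsilyloxy)methyl}pyrrolidine (10 mol%), toluene, rt; then p-TsOH (20 mol%), 80 °C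
Reagents that add atoms: none
Why: Iminium-catalysed asymmetric Michael addition (the diarylprolinol silyl ether shields one enal face and sets the auxiliary C8 centre as R), then acid-induced aldol condensation and tert-butyl ester cleavage/decarboxylation, is a known one-pot entry to 5-alkylcyclohex-2-enones.

Step 2
Reactants: 5 (R)-5-methylcyclohex-2-en-1-one; 6 4-iodobut-1-ene
Product: 7 (5R,6S)-6-(but-3-en-1-yl)-5-methylcyclohex-2-en-1-one
Conditions: LDA, THF, −78 °C; 6, DMPU, −78 → −20 °C
Reagents that add atoms: none
Why: Kinetic α'-deprotonation and SN2 alkylation of the cross-conjugated lithium enolate anti to the neighbouring methyl group should give the trans product, which sets C9.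

Step 3
Reactants: 7 (5R,6S)-6-(but-3-en-1-yl)-5-methylcyclohex-2-en-1-one
Product: 8 (5R,6S)-6-(but-3-en-1-yl)-1,5-dimethylcyclohex-2-en-1-ol (carbinol epimers)
Conditions: MeLi, Et2O, −78 °C; then H2O
Reagents that add atoms: methyllithium, [Li]C
Why: 1,2-Addition of methyllithium to the enone carbonyl brings in C20, and the carbinol configuration is irrelevant because C10 becomes sp2 in the next step.

Step 4
Reactants: 8 tertiary allylic alcohol
Product: 9 (4S,5R)-4-(but-3-en-1-yl)-3,5-dimethylcyclohex-2-en-1-one
Conditions: 2,2,6,6-tetramethyl-1-oxopiperidinium tetrafluoroborate, MeCN, rt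
Reagents that add atoms: none
Why: Oxoammonium-mediated oxidative 1,3-transposition of a tertiary allylic alcohol (Babler–Dauben type) moves the oxygen to C6 and gives the β-methyl enone without touching the terminal alkene.

Step 5
Reactants: 9 (4S,5R)-4-(but-3-en-1-yl)-3,5-dimethylcyclohex-2-en-1-one
Product: 10 (1S,4S,5R)-4-(but-3-en-1-yl)-3,5-dimethylcyclohex-2-en-1-ol (6α-OH)
Conditions: NaBH4, CeCl3·7H2O, MeOH, −78 → 0 °C
Reagents that add atoms: none
Why: Luche 1,2-reduction with axial hydride delivery to the diequatorial half-chair should give the pseudo-equatorial 6α-alcohol cis to the C8 methyl group, as carvone gives cis-carveol.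

Step 6
Reactants: 10 allylic alcohol
Product: 11 5-(but-3-en-1-yl)-4,6-dimethylbicyclo[4.1.0]heptan-2-ol (cyclopropane CH2 = C1 on the α face bridging C5 and C10; 6α-OH, 8α-Me, 9β-butenyl, C20 β)
Conditions: Et2Zn, CH2I2, CH2Cl2, −20 → 0 °C
Reagents that add atoms: diiodomethane, ICI
Why: Hydroxyl-directed Furukawa–Simmons–Smith cyclopropanation delivers CH2 syn to the 6α-OH, so C1 lies α and C20 β (C10 set), and the zinc alkoxide makes the allylic alkene react before the remote vinyl group.

Step 7
Reactants: 11 cyclopropyl carbinol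
Product: 12 5-(but-3-en-1-yl)-4,6-dimethylbicyclo[4.1.0]heptan-2-one (C1 α, C20 β, 8α-Me, 9β-butenyl)
Conditions: Dess–Martin periodinane, CH2Cl2, rt
Reagents that add atoms: none
Why: Dess–Martin oxidation of the secondary alcohol under neutral conditions gives the cyclopropyl ketone without opening the three-membered ring.

Step 8
Reactants: 12 cyclopropyl ketone; 13 methyl vinyl ketone
Product: 17 19,14,15-trinorlabda-4,13(16)-dien-6-one (8α-Me, 9β-butenyl, C20 β), via iodo silyl enol ether 14 (not isolated), via iodoketone 15 (not isolated), via diketone 16 (not isolated)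
Conditions: NaI, TMSCl, MeCN, 0 °C; then EtOH–H2O, Zn, CuI (cat.), 13, ultrasound, rt; then KOH, 70 °C (one flask)
Reagents that add atoms: sodium iodide, [Na+].[I-]; chlorotrimethylsilane, C[Si](C)(C)Cl (their atoms stay only in 14 and 15)
Why: Iodotrimethylsilane made in situ silylates the C6 carbonyl and iodide attacks the cyclopropane CH2 (C1) in an SN2-like homoconjugate opening that breaks the C1–C5 bond to give 14 and, after hydrolysis, 15; zinc/copper then turns the neopentyl C1–I bond into a nucleophilic radical that adds to the CH2 terminus of 13 (C1–C2, Giese-type aqueous conjugate addition), and hydroxide drives the aldol condensation of C5 onto the new methyl ketone (C4=C5). The closest known reaction types are the iodosilane opening of bicyclo[4.1.0]heptan-2-ones, the zinc–copper mediated conjugate addition of alkyl iodides to enones and the aldol half of the Robinson annulation, merged here into a homo-Robinson [3+3] annulation. Ring A closes in a 6-(enolexo)-exo-trig aldol step followed by E1cB loss of water. No new stereocentre arises, since C10 (set in step 6) keeps all bonds that define it and C4 and C5 become sp2. The step needs cleavage of C1–C5 rather than C5–C10, which attack at the only CH2 carbon and overlap of that bond with the carbonyl π system should secure; it also needs the fused aldol mode, which is the sink because the bridged aldol (C3 onto C6) is reversible and cannot dehydrate without a bridgehead alkene, while C7 or the methyl group could only form eight-membered rings. The remote vinyl group should survive because 6-exo capture of the C1 radical is far slower than addition to excess 13.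

Step 9
Reactants: 17 bicyclic enone
Product: 18 14,15-dinorlabd-13(16)-en-6-one (5α-H, 8α-Me/8β-H)
Conditions: Me2CuLi, Et2O, −20 → 0 °C; H2O; then NaOMe (cat.), MeOH, rt
Reagents that add atoms: lithium dimethylcuprate, [Li+].C[Cu-]C
Why: Gilman conjugate addition to an s-cis β,β-dialkyl alkylidene ketone (the pulegone type of acceptor) from the α face away from C20 completes the C4 gem-dimethyl group, and methoxide equilibration gives the more stable trans-decalone, which sets C5 (5α-H).

Step 10
Reactants: 18 decalone
Product: 19 14,15-dinorlabda-7,13(16)-dien-6-one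
Conditions: IBX, DMSO–fluorobenzene, 75 °C
Reagents that add atoms: none
Why: IBX dehydrogenation through the enol can only run towards C7–C8, because C4 and C10 next to C5 are quaternary, and it erases the auxiliary C8 stereocentre.

Step 11
Reactants: 19 enone
Product: 21 8α-hydroxy-14,15-dinorlabd-13(16)-en-6-one, via boryl ketone 20 (not isolated)
Conditions: B2pin2, CuCl (5 mol%), DPEphos, NaOt-Bu (cat.), MeOH, THF, rt; then NaBO3·4H2O, THF–H2O
Reagents that add atoms: bis(pinacolato)diboron, CC1(C)OB(OC1(C)C)B1OC(C)(C)C(C)(C)O1; sodium perborate, [Na+].[Na+].O[B-]1(O)OO[B-](O)(O)OO1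
Why: Copper(I)-catalysed conjugate borylation of the β-methyl enone should occur on the α face, anti to the axial C20 methyl group, and perborate oxidation with retention gives the 8α tertiary alcohol (C8 set).

Step 12
Reactants: 21 β-hydroxy ketone
Product: 22 14,15-dinorlabd-13(16)-ene-6α,8α-diol
Conditions: Li, NH3(l)–THF, t-BuOH, −78 °C
Reagents that add atoms: none
Why: Dissolving-metal reduction of the hindered cyclohexanone leads to the thermodynamically preferred equatorial alcohol and so sets C6 as 6α-OH, where hydrides would attack from the α face and give the axial epimer, and the isolated vinyl group is inert.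

Step 13
Reactants: 22 diol
Product: 23 6α,8α-dihydroxy-14,15-dinorlabdan-13-one
Conditions: PdCl2 (10 mol%), CuCl, O2 (1 atm), DMF–H2O, rt
Reagents that add atoms: water, O
Why: Tsuji–Wacker oxidation converts the only alkene, a terminal one, with Markovnikov selectivity into the methyl ketone.

Step 14
Reactants: 23 methyl ketone
Product: 24 (13R)-13,14-epoxy-15-norlabdane-6α,8α-diol
Conditions: Me3S(O)Cl, NaH, THF; (R)-La–Li3–tris(binaphthoxide) (5 mol%), tris(2,4,6-trimethoxyphenyl)phosphine oxide (5 mol%), MS 5 Å, THF, rt
Reagents that add atoms: trimethylsulfoxonium chloride, C[S+](C)(C)=O.[Cl-]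
Why: Catalytic asymmetric Corey–Chaykovsky epoxidation of a methyl ketone, in which the chiral binaphthoxide complex tells methyl from the CH2 chain and delivers CH2 (C14) to the Si face, sets C13 (R).

Step 15
Reactants: 24 epoxide
Product: 25 (13R)-labd-14-ene-6α,8α,13-triol (6α-hydroxysclareol)
Conditions: Me3SI, n-BuLi (excess ylide), THF, −10 °C → rt
Reagents that add atoms: trimethylsulfonium iodide, C[S+](C)C.[I-]
Why: Dimethylsulfonium methylide opens the epoxide at its CH2 terminus and the γ-oxido sulfonium salt eliminates dimethyl sulfide (one-carbon homologation of a terminal epoxide to an allylic alcohol), so the C13–O bond and its configuration stay untouched.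

Step 16
Reactants: 25 triol; 26 angelic acid
Product: 28 6α-angeloyloxysclareol (target), via mixed anhydride 27 (not isolated)
Conditions: 26, 2,4,6-trichlorobenzoyl chloride, Et3N, toluene, rt; then 25, 80 °C
Reagents that add atoms: 2,4,6-trichlorobenzoyl chloride, O=C(Cl)c1c(Cl)cc(Cl)cc1Cl (its atoms stay only in 27)
Why: Yamaguchi-type mixed-anhydride acylation without nucleophilic catalyst is a known way to angelates without Z→E isomerisation, and only the secondary equatorial 6α-OH should react because the C8 and C13 alcohols are tertiary.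

Compound list
1 | tert-butyl acetoacetate | CC(=O)CC(=O)OC(C)(C)C | starting material
2 | (E)-crotonaldehyde | C/C=C/C=O | starting material
3 | tert-butyl (3R)-2-acetyl-3-methyl-5-oxopentanoate (C2 epimers) | CC(=O)C(C(=O)OC(C)(C)C)[C@H](C)CC=O | intermediate
4 | tert-butyl (6R)-6-methyl-2-oxocyclohex-3-ene-1-carboxylate | O=C1C=CC[C@@H](C)C1C(=O)OC(C)(C)C | intermediate
5 | (R)-5-methylcyclohex-2-en-1-one | C[C@@H]1CC=CC(=O)C1 | intermediate
6 | 4-iodobut-1-ene | C=CCCI | starting material
7 | (5R,6S)-6-(but-3-en-1-yl)-5-methylcyclohex-2-en-1-one | O=C1C=CC[C@@H](C)[C@@H]1CCC=C | intermediate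
8 | (5R,6S)-6-(but-3-en-1-yl)-1,5-dimethylcyclohex-2-en-1-ol (carbinol epimers) | CC1(O)C=CC[C@@H](C)[C@@H]1CCC=C | intermediate
9 | (4S,5R)-4-(but-3-en-1-yl)-3,5-dimethylcyclohex-2-en-1-one | O=C1C=C(C)[C@@H](CCC=C)[C@H](C)C1 | intermediate
10 | (1S,4S,5R)-4-(but-3-en-1-yl)-3,5-dimethylcyclohex-2-en-1-ol | O[C@@H]1C=C(C)[C@@H](CCC=C)[C@H](C)C1 | intermediate
11 | 5-(but-3-en-1-yl)-4,6-dimethylbicyclo[4.1.0]heptan-2-ol (CH2 bridge and OH α) | O[C@@H]1[C@@H]2C[C@]2(C)[C@@H](CCC=C)[C@H](C)C1 | intermediate
12 | 5-(but-3-en-1-yl)-4,6-dimethylbicyclo[4.1.0]heptan-2-one (CH2 bridge α) | O=C1[C@@H]2C[C@]2(C)[C@@H](CCC=C)[C@H](C)C1 | intermediate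
13 | methyl vinyl ketone | C=CC(C)=O | starting material
14 | trimethylsilyl enol ether (C5=C6) of 15 | C[Si](C)(C)OC1=C[C@](C)(CI)[C@@H](CCC=C)[C@H](C)C1 | intermediate
15 | 4-(but-3-en-1-yl)-3-(iodomethyl)-3,5-dimethylcyclohexan-1-one (CH2I α, C20 β) | O=C1C[C@](C)(CI)[C@@H](CCC=C)[C@H](C)C1 | intermediate
16 | 4-(but-3-en-1-yl)-3,5-dimethyl-3-(4-oxopentyl)cyclohexan-1-one | O=C1C[C@](C)(CCCC(C)=O)[C@@H](CCC=C)[C@H](C)C1 | intermediate
17 | 19,14,15-trinorlabda-4,13(16)-dien-6-one (8α-Me) | CC1=C2C(=O)C[C@@H](C)[C@H](CCC=C)[C@@]2(C)CCC1 | intermediate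
18 | 14,15-dinorlabd-13(16)-en-6-one (5α-H, 8α-Me) | C=CCC[C@@H]1[C@@]2(C)CCCC(C)(C)[C@@H]2C(=O)C[C@H]1C | intermediate
19 | 14,15-dinorlabda-7,13(16)-dien-6-one | C=CCC[C@@H]1[C@@]2(C)CCCC(C)(C)[C@@H]2C(=O)C=C1C | intermediate
20 | 8α-(pinacolatoboryl)-14,15-dinorlabd-13(16)-en-6-one | C=CCC[C@@H]1[C@@]2(C)CCCC(C)(C)[C@@H]2C(=O)C[C@@]1(C)B3OC(C)(C)C(C)(C)O3 | intermediate
21 | 8α-hydroxy-14,15-dinorlabd-13(16)-en-6-one | C=CCC[C@@H]1[C@@]2(C)CCCC(C)(C)[C@@H]2C(=O)C[C@@]1(C)O | intermediate
22 | 14,15-dinorlabd-13(16)-ene-6α,8α-diol | C=CCC[C@@H]1[C@@]2(C)CCCC(C)(C)[C@@H]2[C@@H](O)C[C@@]1(C)O | intermediate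
23 | 6α,8α-dihydroxy-14,15-dinorlabdan-13-one | CC(=O)CC[C@@H]1[C@@]2(C)CCCC(C)(C)[C@@H]2[C@@H](O)C[C@@]1(C)O | intermediate
24 | (13R)-13,14-epoxy-15-norlabdane-6α,8α-diol | C[C@]1(CO1)CC[C@@H]2[C@@]3(C)CCCC(C)(C)[C@@H]3[C@@H](O)C[C@@]2(C)O | intermediate
25 | (13R)-labd-14-ene-6α,8α,13-triol | C=C[C@](C)(O)CC[C@@H]1[C@@]2(C)CCCC(C)(C)[C@@H]2[C@@H](O)C[C@@]1(C)O | intermediate
26 | angelic acid, (Z)-2-methylbut-2-enoic acid | C/C=C(/C)C(=O)O | starting material
27 | angelic 2,4,6-trichlorobenzoic anhydride | C/C=C(/C)C(=O)OC(=O)c1c(Cl)cc(Cl)cc1Cl | intermediate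
28 | 6α-angeloyloxysclareol | C=C[C@](C)(O)CC[C@@H]1[C@@]2(C)CCCC(C)(C)[C@@H]2[C@@H](OC(=O)/C(C)=C\C)C[C@@]1(C)O | target

Total step count: 16. Longest linear sequence: 16 steps (from 1 and 2 to 28).

Steps most likely to fail

Step 9. The methyl transfer to the tetrasubstituted, C10-flanked enone may stall, or 1,2-addition and enolisation may take over.

Step 8. The C1 radical may be reduced before it meets the acceptor, the iodoketone may re-close to the cyclopropane, or the aldol stage may stop in the bridged mode. The fallback sets out from 12 and uses polar C–C activation instead of a radical.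
- 2-(2-Bromoethyl)-2-methyl-1,3-dioxolane and zinc give [2-(2-methyl-1,3-dioxolan-2-yl)ethyl]zinc bromide F1.
- Nickel/terpyridine-catalysed ring-opening cross-coupling of 12 with F1 and TMSCl gives the γ-alkylated silyl enol ether F2.
- Aqueous HCl cleaves silyl enol ether and ketal, so the route comes back at 16, now isolated, which KOH condenses to 17.

Step 14. Binding of the free hydroxyl groups to the rare-earth catalyst, or hemiketal formation between 8-OH and C13, may erode facial selectivity or turnover. The fallback sets out from 23 and forms the C13–C14 bond directly by titanium/chiral bis(sulfonamide) diol-catalysed asymmetric addition of divinylzinc to the methyl ketone. It comes back at 25 and skips 24.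

Further compounds
F1 | step 8 | [2-(2-methyl-1,3-dioxolan-2-yl)ethyl]zinc bromide | CC1(CC[Zn]Br)OCCO1
F2 | step 8 | trimethylsilyl enol ether (C5=C6) of 4-(but-3-en-1-yl)-3,5-dimethyl-3-[3-(2-methyl-1,3-dioxolan-2-yl)propyl]cyclohexan-1-one | C[Si](C)(C)OC1=C[C@](C)(CCCC2(C)OCCO2)[C@@H](CCC=C)[C@H](C)C1
F0 | step 14 | none | none
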